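the same everywhere: reagent in the second phase 0.598 M

|  | substrate | remark | time | volume of the second phase over the first |
|---|---|---|---|---|
| violet | 0.23 M | run made earlier |  |  |
| grey | 0.35 M | run made earlier |  |  |
| flask | 0.46 M |  | 25 h | 0.25 |

| run | time / h | target / % | substrate / % |
|---|---|---|---|
| violet | 2.50 | 12.5 | 81.6 |
| violet | 4.00 | 16.3 | 72.1 |
| violet | 6.00 | 19.5 | 63.4 |
| violet | 8.00 | 19.9 | 56.0 |
| violet | 12.0 | 18.5 | 46.1 |
| violet | 20.0 | 14.7 | 34.0 |
| violet | 30.0 | 10.6 | 25.5 |
| grey | 2.50 | 12.3 | 80.4 |
| grey | 4.00 | 15.0 | 70.9 |
| grey | 6.00 | 16.4 | 60.6 |
| grey | 8.00 | 16.4 | 52.5 |
| grey | 12.0 | 14.5 | 41.7 |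
| grey | 20.0 | 11.2 | 30.0 |
| grey | 30.0 | 8.2 | 22.1 |

(readings scatter by 0.3 percentage points)

- percent here means substrate units held: one self-condensation product or side product counts as two
- in the second phase: reagent in the second phase; everything else is in the first
- charges count per volume of the first phase; a concentration in a rate is the amount of a species over the volume of its own phase; every rate counts per litre of the first phase
- what was read earlier has a scatter of 0.3 percentage points, one standard deviation
- reactions considered so far: substrate + target -> side product; reagent in the reaction phase <-> reagent in the second phase; substrate + reagent in the reaction phase <-> target; reagent in the reaction phase + target -> over-reacted product; 2 substrate -> self-condensation product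
- the earlier runs hold the two phases in the same ratio of volumes as the flask asked about

1. the target standing at 25 h, as a percentage of the substrate charged
2. the change that raises the amount of target at 25 h, in percent of the substrate charged most ("none" if none brings more than 2 percentage points) (epsilon / gamma / none)
3. amount of target at 25 h, in percent of the substrate charged, after epsilon

- epsilon: doubling the transfer coefficient of the reagent in the second phase, all else as stated
- gamma: doubling the amount of reagent in the second phase, all else as stated

I start by adding two columns: substrate plus target, which I call the pool P, in percent of the substrate charged.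

Does the split inside P hold still? Nearly, late on. As read, target over substrate goes from 0.401 at 12.0 h to 0.416 at 30.0 h in violet, and from 0.348 to 0.371 in grey.

Then how fast does P drain? With a fixed split, substrate and target each scale with P, so a loss in which they meet runs with P squared. Summed over time, such a second-order decay has a plain result: the reciprocal of P, taken as a fraction of the charge, climbs by a fixed amount each hour. Between those readings the climb is 0.0679 h⁻¹ in violet and 0.0845 h⁻¹ in grey, so it is faster in grey, the run charged with more substrate.

What does that give at 0.46 M? Carried straight along the charge, the hourly climb of the reciprocal of P, the drain constant m, becomes 0.0997 h⁻¹ for the flask. The reciprocal at 12.0 h, carried the same way, is 1.99. So my estimate of the flask's pool at 25 h is 30.4%. With the ratio read at 30.0 h, carried the same way to 0.330, I reckon target at 7.55%.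

The forecast gives 7.8%, a little above mine, names none as the best change and gives 7.7% after epsilon, holding that “the reversible step sits near equilibrium”.

The flask gives 7.74%, none as the best change (epsilon −0.026 percentage points, gamma 0.11 points), and 7.71% after epsilon.

    substrate + target → side product (k = 0.380 M⁻¹ h⁻¹)
    reagent in the reaction phase ⇌ reagent in the second phase, rate k2*([reagent in the reaction phase] - [reagent in the second phase]/K2) per volume of the first phase (partition coefficient = 0.880, kL = 0.800 h⁻¹)
    substrate + reagent in the reaction phase ⇌ target (K = 1.50 M⁻¹, k = 0.170 M⁻¹ h⁻¹)
    reagent in the reaction phase + target → over-reacted product (k = 0.110 M⁻¹ h⁻¹)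
    2 substrate → self-condensation product (k = 0.0260 M⁻¹ h⁻¹)

In the flask at 25.0 h, the step from substrate and reagent in the reaction phase to target relaxes, both ways together, with a half-life of 3.80 h, short against the 25 h, while target is made at 0.541 times the rate at which it is used up, each step taken net. The flask's pool climbs in reciprocal by 0.101 h⁻¹ over the second half of the time, against m of 0.0997 h⁻¹. For the neighbour flask charged with 0.18 M and read at the same 25 h, m is 0.0610 h⁻¹, which gives a pool of 44.6%, and that neighbour holds substrate plus target of 44.7%.

The numbers in the tables were computed on assumed constants; the scatter is artificial.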